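**Plan**
- Locants: unit 1 is the flavone joined at C6 (plain locants, B ring primed). Unit 2 is the flavone joined at C8 (double-primed locants, B ring triple-primed). The retrosynthesis first cuts the O-benzyl, O5''-CH3 and O7''-CH3 bonds, then the C6-C8'' biaryl bond, and last the O1-C2 and C2-C3 bonds of each pyrone.
- Enabling feature: C6-C8'' is flanked by four ortho oxygens (O5 and O7 on ring A of unit 1, O7'' and O1'' on unit 2). One CH2 can span O5 and O7'', so that C6, C5, O5, CH2, O7'', C7'' and C8'' form a seven-membered 1,3-dioxepine once the biaryl bond exists.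
- Forward: ring C of each unit is closed from a 2'-hydroxychalcone. Iodine is then placed at C6 (steered by the chelated 5-OH) and at C8'' (5''-O-methyl, free 7''-OH).
- The halves are joined as an O5-CH2-O7'' acetal, the dioxepine ring closes in the coupling, and it is opened again afterwards. Methylation of O7'' and one BCl3 deprotection finish the route.
- Stereochemistry: the target has no stereocentre, the E alkenes of both chalcones are consumed on cyclisation, and the biaryl axis forms as a racemate.

Key step: step 11

Assumption: the target is drawn without a descriptor for the C6-C8'' axis, so the racemic mixture of atropisomers is taken as the goal.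

**Step 1**
Reactants: 1 2',6'-dihydroxy-4'-methoxyacetophenone
Product: 2 2'-hydroxy-4'-methoxy-6'-(methoxymethoxy)acetophenone
Conditions: MOMCl (1.1 equiv), K2CO3, acetone, 0 °C to rt
Reagents that add atoms: chloromethyl methyl ether (MOMCl), COCCl
Why: This is a Williamson-type O-alkylation in which the two hydroxyls are equivalent, and once one is capped the other is held in a hydrogen bond to the ketone and reacts far more slowly, so the mono-ether should prevail.

**Step 2**
Reactants: 2 2'-hydroxy-4'-methoxy-6'-(methoxymethoxy)acetophenone; 3 4-benzyloxybenzaldehyde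
Product: 4 (E)-4-benzyloxy-2'-hydroxy-4'-methoxy-6'-(methoxymethoxy)chalcone
Conditions: KOH, EtOH-H2O, rt
Reagents that add atoms: none
Why: In this Claisen-Schmidt condensation the acetophenone enolate adds to the non-enolisable aldehyde and E1cB loss of water gives the conjugated E-enone, while MOM and benzyl ethers are inert to hydroxide.

**Step 3**
Reactants: 4 (E)-4-benzyloxy-2'-hydroxy-4'-methoxy-6'-(methoxymethoxy)chalcone
Product: 6 4'-benzyloxy-5-hydroxy-7-methoxyflavone, via 5-O-methoxymethyl flavone 5 (not isolated)
Conditions: I2 (10 mol %), DMSO, 120 °C; then conc. HCl, MeOH-THF, 60 °C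
Reagents that add atoms: none
Why: The iodine/DMSO oxidative cyclisation of a 2'-hydroxychalcone (6-endo oxa-Michael closure of O1-C2, then dehydrogenation with DMSO as terminal oxidant) builds ring C and acid methanolysis strips the labile peri MOM group, and early MOM loss is harmless because either ortho oxygen would give the same flavone.

**Step 4**
Reactants: 6 4'-benzyloxy-5-hydroxy-7-methoxyflavone
Product: 7 4'-benzyloxy-5-hydroxy-6-iodo-7-methoxyflavone
Conditions: BnMe3N·ICl2 (1.1 equiv), CaCO3, CH2Cl2-MeOH, rt
Reagents that add atoms: benzyltrimethylammonium dichloroiodate, C[N+](C)(C)Cc1ccccc1.Cl[I-]Cl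
Why: This electrophilic aromatic iodination uses a dichloroiodate salt known to attack 5-hydroxy-7-alkoxyflavones at C6, ortho to the chelated 5-hydroxyl, while CaCO3 takes up HCl and the deactivated B ring stays untouched.

**Step 5**
Reactants: 8 2',4'-dihydroxy-6'-methoxyacetophenone
Product: 9 2'-hydroxy-6'-methoxy-4'-(methoxymethoxy)acetophenone
Conditions: MOMCl (1.1 equiv), K2CO3, acetone, 0 °C to rt
Reagents that add atoms: chloromethyl methyl ether (MOMCl), COCCl
Why: In this Williamson-type O-alkylation the 4'-hydroxyl is the more acidic and is not hydrogen-bonded, whereas the 2'-hydroxyl is chelated to the ketone, so one equivalent of MOMCl should go to O4'.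

**Step 6**
Reactants: 9 2'-hydroxy-6'-methoxy-4'-(methoxymethoxy)acetophenone; 3 4-benzyloxybenzaldehyde
Product: 10 (E)-4-benzyloxy-2'-hydroxy-6'-methoxy-4'-(methoxymethoxy)chalcone
Conditions: KOH, EtOH-H2O, rt
Reagents that add atoms: none
Why: This Claisen-Schmidt condensation runs as in step 2, and capping O4' keeps the ketone ring from becoming a doubly charged, unreactive phenoxide-enolate.

**Step 7**
Reactants: 10 (E)-4-benzyloxy-2'-hydroxy-6'-methoxy-4'-(methoxymethoxy)chalcone
Product: 12 4'-benzyloxy-7-hydroxy-5-methoxyflavone, via 7-O-methoxymethyl flavone 11 (not isolated)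
Conditions: I2 (10 mol %), DMSO, 120 °C; then conc. HCl, MeOH-THF, 60 °C
Reagents that add atoms: none
Why: The iodine/DMSO oxidative cyclisation closes ring C through the only oxygen that can reach the enone (O2'), and acid methanolysis of the MOM ether then frees the 7-hydroxyl, so partial MOM loss in the first stage changes nothing.

**Step 8**
Reactants: 12 4'-benzyloxy-7-hydroxy-5-methoxyflavone
Product: 13 4'-benzyloxy-7-hydroxy-8-iodo-5-methoxyflavone
Conditions: NIS (1.0 equiv), DMF, rt, dark
Reagents that add atoms: N-iodosuccinimide, O=C1CCC(=O)N1I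
Why: In this electrophilic aromatic iodination of a phenol both C6 and C8 are ortho to the free 7-hydroxyl, but with O5 alkylated no chelated hydroxyl steers to C6 and C8 (flanked only by O7 and the tied-back O1) is the more nucleophilic and less crowded site, in line with the known 8-selectivity of NIS on 7-hydroxy-5-alkoxyflavones; the regiochemistry is to be confirmed by HMBC before going on.

**Step 9**
Reactants: 13 4'-benzyloxy-7-hydroxy-8-iodo-5-methoxyflavone; 14 chloromethyl methyl sulfide
Product: 15 4'-benzyloxy-8-iodo-5-methoxy-7-(methylsulfanylmethoxy)flavone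
Conditions: NaH, DMF, 0 °C to rt
Reagents that add atoms: none
Why: Williamson O-alkylation of the acidic 7-phenoxide with an α-chloro sulfide gives the O,S-acetal (methylthiomethyl ether), and the aryl iodide and the other ethers are inert to NaH at this temperature.

**Step 10**
Reactants: 15 4'-benzyloxy-8-iodo-5-methoxy-7-(methylsulfanylmethoxy)flavone; 7 4'-benzyloxy-5-hydroxy-6-iodo-7-methoxyflavone
Product: 17 formaldehyde acetal joining O5 of 6-iodo unit 1 to O7'' of 8''-iodo unit 2, via chloromethyl ether 16 (not isolated)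
Conditions: 15, SO2Cl2 (1.0 equiv), cyclohexene, CH2Cl2, −78 to 0 °C, concentrate; then 7, NaH, DMF, 0 °C to rt
Reagents that add atoms: sulfuryl chloride, O=S(=O)(Cl)Cl (its chlorine stays in 16 only and is lost again on the way to 17)
Why: Chlorinolysis of the O,S-acetal (chlorosulfonium formation and collapse to the aryl chloromethyl ether, with cyclohexene trapping MeSCl before it can attack C6'') is followed by Williamson alkylation of the 5-phenoxide of 7, whose low nucleophilicity is offset by the high reactivity of an α-chloro ether, as in the 5-O-methoxymethylation of flavones.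

**Step 11**
Reactants: 17 formaldehyde acetal joining O5 of 6-iodo unit 1 to O7'' of 8''-iodo unit 2
Product: 19 4',4'''-bis(benzyloxy)-7,5''-dimethoxy-5,7''-(methylenedioxy)-6,8''-biflavone (methylene-bridged biflavone), via 8''-trimethylstannyl 6-iodo acetal 18 (not isolated)
Conditions: Me6Sn2 (1.05 equiv, slow addition), Pd(PPh3)4 (10 mol %), 1,4-dioxane (5 mM), 100 °C
Reagents that add atoms: hexamethylditin, C[Sn](C)(C)[Sn](C)(C)C (its Me3Sn group stays in 18 only; 19 takes up no atoms)
Why: Zerovalent palladium should insert first into the less crowded C8''-I bond (one neighbour is the tied-back ring oxygen O1''), and transmetalation with the ditin followed by reductive elimination gives arylstannane 18; the reverse order of events would lead to the same product. Insertion into the remaining C6-I bond, intramolecular tin-to-palladium transfer of C8'' and reductive elimination then forge C6-C8'', which makes this a Stille-Kelly coupling, the ditin-mediated cyclisation of tethered aryl dihalides. The single ring closed is the seven-membered dibenzo[d,f][1,3]dioxepine (C6, C5, O5, CH2, O7'', C7'', C8''), formed by ring-contracting reductive elimination from an eight-membered diarylpalladacycle with both new-bond carbons inside the ring. No stereocentre is created and the new axis arises as a racemate. The step needs cross- over homo-coupling and 6,8'' regiochemistry, both fixed by the O5-CH2-O7'' bridge and the iodine positions, and it needs cyclisation to beat oligomerisation and double stannylation, which high dilution and a ditin charge held near one equivalent should secure. The neutral medium leaves the pyrone carbonyls, the benzyl ethers and the acetal untouched.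

**Step 12**
Reactants: 19 methylene-bridged biflavone
Product: 20 4',4'''-bis(benzyloxy)-5,7''-dihydroxy-7,5''-dimethoxy-6,8''-biflavone
Conditions: conc. HCl, MeOH-THF, 60 °C
Reagents that add atoms: none
Why: In this acid-catalysed transacetalisation, protonation of the basic pyrone carbonyl of unit 1 places a proton next to the peri O5 and makes it a good leaving group, methanol carries the bridge carbon away as an inert acetal so that no formaldehyde is left to attack the A rings, and benzyl and methyl ethers survive at a temperature far below that of a Wessely-Moser rearrangement.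

**Step 13**
Reactants: 20 4',4'''-bis(benzyloxy)-5,7''-dihydroxy-7,5''-dimethoxy-6,8''-biflavone
Product: 21 4',4'''-bis(benzyloxy)-5-hydroxy-7,5'',7''-trimethoxy-6,8''-biflavone
Conditions: MeI (1.5 equiv), K2CO3, acetone, 40 °C
Reagents that add atoms: iodomethane, CI
Why: This Williamson methylation goes to the only non-chelated phenol (7''-OH) because the 5-hydroxyl is hydrogen-bonded to C4=O and crowded, and any stray methylation at O5 would be erased by the peri-selective cleavage of step 14.

**Step 14**
Reactants: 21 4',4'''-bis(benzyloxy)-5-hydroxy-7,5'',7''-trimethoxy-6,8''-biflavone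
Product: 22 5,5'',4',4'''-tetrahydroxy-7,7''-dimethoxy-6,8''-biflavone (7,7''-di-O-methylagathisflavone, DMGF)
Conditions: BCl3 (excess), C6HMe5, CH2Cl2, −78 °C to rt; then H2O
Reagents that add atoms: none
Why: BCl3 ether cleavage removes the aryl benzyl ethers at low temperature with pentamethylbenzene as a non-basic benzyl cation scavenger, the peri 5''-O-methyl goes on warming through the carbonyl-boron chelate, and the non-chelating 7- and 7''-methyl ethers are not cleaved by BCl3 under these conditions.

**Compound list**
1 | 2',6'-dihydroxy-4'-methoxyacetophenone | CC(=O)c1c(O)cc(OC)cc1O | starting material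
2 | 2'-hydroxy-4'-methoxy-6'-(methoxymethoxy)acetophenone | CC(=O)c1c(O)cc(OC)cc1OCOC | intermediate
3 | 4-benzyloxybenzaldehyde | O=Cc1ccc(OCc2ccccc2)cc1 | starting material
4 | (E)-4-benzyloxy-2'-hydroxy-4'-methoxy-6'-(methoxymethoxy)chalcone | COCOc1cc(OC)cc(O)c1C(=O)/C=C/c1ccc(OCc2ccccc2)cc1 | intermediate
5 | 4'-benzyloxy-7-methoxy-5-(methoxymethoxy)flavone | COCOc1cc(OC)cc2oc(-c3ccc(OCc4ccccc4)cc3)cc(=O)c12 | intermediate
6 | 4'-benzyloxy-5-hydroxy-7-methoxyflavone | COc1cc(O)c2c(=O)cc(-c3ccc(OCc4ccccc4)cc3)oc2c1 | intermediate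
7 | 4'-benzyloxy-5-hydroxy-6-iodo-7-methoxyflavone | COc1cc2oc(-c3ccc(OCc4ccccc4)cc3)cc(=O)c2c(O)c1I | intermediate
8 | 2',4'-dihydroxy-6'-methoxyacetophenone | CC(=O)c1c(O)cc(O)cc1OC | starting material
9 | 2'-hydroxy-6'-methoxy-4'-(methoxymethoxy)acetophenone | CC(=O)c1c(O)cc(OCOC)cc1OC | intermediate
10 | (E)-4-benzyloxy-2'-hydroxy-6'-methoxy-4'-(methoxymethoxy)chalcone | COCOc1cc(O)c(C(=O)/C=C/c2ccc(OCc3ccccc3)cc2)c(OC)c1 | intermediate
11 | 4'-benzyloxy-5-methoxy-7-(methoxymethoxy)flavone | COCOc1cc(OC)c2c(=O)cc(-c3ccc(OCc4ccccc4)cc3)oc2c1 | intermediate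
12 | 4'-benzyloxy-7-hydroxy-5-methoxyflavone | COc1cc(O)cc2oc(-c3ccc(OCc4ccccc4)cc3)cc(=O)c12 | intermediate
13 | 4'-benzyloxy-7-hydroxy-8-iodo-5-methoxyflavone | COc1cc(O)c(I)c2oc(-c3ccc(OCc4ccccc4)cc3)cc(=O)c12 | intermediate
14 | chloromethyl methyl sulfide | CSCCl | starting material
15 | 4'-benzyloxy-8-iodo-5-methoxy-7-(methylsulfanylmethoxy)flavone | COc1cc(OCSC)c(I)c2oc(-c3ccc(OCc4ccccc4)cc3)cc(=O)c12 | intermediate
16 | 4'-benzyloxy-7-(chloromethoxy)-8-iodo-5-methoxyflavone | COc1cc(OCCl)c(I)c2oc(-c3ccc(OCc4ccccc4)cc3)cc(=O)c12 | intermediate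
17 | formaldehyde acetal joining O5 of 4'-benzyloxy-6-iodo-7-methoxyflavone (unit 1) to O7'' of 4'''-benzyloxy-8''-iodo-5''-methoxyflavone (unit 2) | COc1cc2oc(-c3ccc(OCc4ccccc4)cc3)cc(=O)c2c(OCOc2cc(OC)c3c(=O)cc(-c4ccc(OCc5ccccc5)cc4)oc3c2I)c1I | intermediate
18 | the same acetal with SnMe3 in place of iodine at C8'' (C6 still iodinated) | COc1cc2oc(-c3ccc(OCc4ccccc4)cc3)cc(=O)c2c(OCOc2cc(OC)c3c(=O)cc(-c4ccc(OCc5ccccc5)cc4)oc3c2[Sn](C)(C)C)c1I | intermediate
19 | 4',4'''-bis(benzyloxy)-7,5''-dimethoxy-5,7''-(methylenedioxy)-6,8''-biflavone (dibenzo[d,f][1,3]dioxepine core, racemic axis) | COc1cc2oc(-c3ccc(OCc4ccccc4)cc3)cc(=O)c2c2OCOc3cc(OC)c4c(=O)cc(-c5ccc(OCc6ccccc6)cc5)oc4c3-c12 | intermediate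
20 | 4',4'''-bis(benzyloxy)-5,7''-dihydroxy-7,5''-dimethoxy-6,8''-biflavone | COc1cc2oc(-c3ccc(OCc4ccccc4)cc3)cc(=O)c2c(O)c1-c1c(O)cc(OC)c2c(=O)cc(-c3ccc(OCc4ccccc4)cc3)oc12 | intermediate
21 | 4',4'''-bis(benzyloxy)-5-hydroxy-7,5'',7''-trimethoxy-6,8''-biflavone | COc1cc2oc(-c3ccc(OCc4ccccc4)cc3)cc(=O)c2c(O)c1-c1c(OC)cc(OC)c2c(=O)cc(-c3ccc(OCc4ccccc4)cc3)oc12 | intermediate
22 | 5,5'',4',4'''-tetrahydroxy-7,7''-dimethoxy-6,8''-biflavone (DMGF) | COc1cc2oc(-c3ccc(O)cc3)cc(=O)c2c(O)c1-c1c(OC)cc(O)c2c(=O)cc(-c3ccc(O)cc3)oc12 | target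

**Step count**
Total step count: 14.
Longest linear sequence: 10 steps (steps 5 to 14, from 8). The unit 1 branch (steps 1 to 4) joins at step 10.

**Steps most likely to fail**

**Step 11.**
- Risk: transmetalation at a carbon flanked by two oxygens is slow, so hydrodeiodination, stannylation of both iodides or intermolecular coupling may outrun ring closure.
- Fallback: the nucleophilic partner is fixed before the tether is made, and the same ring is closed by an intramolecular Suzuki-Miyaura coupling.
- Setting out from 15, Miyaura borylation (B2pin2, KOAc, PdCl2(dppf), dioxane, 90 °C) should give 4'-benzyloxy-5-methoxy-7-(methylsulfanylmethoxy)-8-(pinacolatoboryl)flavone F1.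
- SO2Cl2 with cyclohexene in CH2Cl2 converts F1 into 4'-benzyloxy-7-(chloromethoxy)-5-methoxy-8-(pinacolatoboryl)flavone F2.
- F2 alkylates the sodium salt of 7 in DMF to the iodide-boronate formaldehyde acetal F3.
- Pd(OAc)2, SPhos and K3PO4 in toluene-H2O at 90 °C under high dilution then form C6-C8'', and the sequence comes back to the route at 19.

**Step 10.**
- Risk: the chloromethyl ether may hydrolyse, ring chlorination or sulfenylation may occur while it is made, and O-alkylation of the crowded, chelated 5-phenoxide may be too slow.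
- Fallback: the roles of the partners are exchanged, so the hindered oxygen carries the electrophilic carbon and the unhindered, more acidic 7-phenoxide does the displacement.
- Setting out from 7, NaH and 14 in DMF should give 4'-benzyloxy-6-iodo-7-methoxy-5-(methylsulfanylmethoxy)flavone F4.
- SO2Cl2 with cyclohexene turns F4 into 4'-benzyloxy-5-(chloromethoxy)-6-iodo-7-methoxyflavone F5.
- The sodium salt of 13 in DMF displaces the chloride of F5, and the sequence comes back to the route at 17.

**Step 12.**
- Risk: the diaryl acetal may resist methanolysis because only an aryloxymethyl cation is left behind. Forcing acid would invite loss of the benzyl ethers and Wessely-Moser ring opening and reclosure of unit 1, which would scramble the 6-linkage.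
- Fallback: the end game is reordered around chelation-directed Lewis acid dealkylation.
- Setting out from 19, BCl3 (2.2 equiv, one held at each pyrone carbonyl) in CH2Cl2 at −78 to −20 °C, then water, should cut both peri O-C bonds (O5-CH2 and O5''-CH3). This gives 4',4'''-bis(benzyloxy)-5,5'',7''-trihydroxy-7-methoxy-6,8''-biflavone F6.
- MeI and K2CO3 in acetone methylate the only non-chelated phenol of F6 to give 4',4'''-bis(benzyloxy)-5,5''-dihydroxy-7,7''-dimethoxy-6,8''-biflavone F7.
- Hydrogenolysis (H2, Pd/C, THF-MeOH) removes both benzyl groups, and the sequence comes back to the route at 22.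

**Further compounds**
F1 | step 11 | 4'-benzyloxy-5-methoxy-7-(methylsulfanylmethoxy)-8-(pinacolatoboryl)flavone | COc1cc(OCSC)c(B2OC(C)(C)C(C)(C)O2)c2oc(-c3ccc(OCc4ccccc4)cc3)cc(=O)c12
F2 | step 11 | 4'-benzyloxy-7-(chloromethoxy)-5-methoxy-8-(pinacolatoboryl)flavone | COc1cc(OCCl)c(B2OC(C)(C)C(C)(C)O2)c2oc(-c3ccc(OCc4ccccc4)cc3)cc(=O)c12
F3 | step 11 | formaldehyde acetal joining O5 of 6-iodo unit 1 to O7'' of 8''-(pinacolatoboryl) unit 2 | COc1cc2oc(-c3ccc(OCc4ccccc4)cc3)cc(=O)c2c(OCOc2cc(OC)c3c(=O)cc(-c4ccc(OCc5ccccc5)cc4)oc3c2B2OC(C)(C)C(C)(C)O2)c1I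
F4 | step 10 | 4'-benzyloxy-6-iodo-7-methoxy-5-(methylsulfanylmethoxy)flavone | COc1cc2oc(-c3ccc(OCc4ccccc4)cc3)cc(=O)c2c(OCSC)c1I
F5 | step 10 | 4'-benzyloxy-5-(chloromethoxy)-6-iodo-7-methoxyflavone | COc1cc2oc(-c3ccc(OCc4ccccc4)cc3)cc(=O)c2c(OCCl)c1I
F6 | step 12 | 4',4'''-bis(benzyloxy)-5,5'',7''-trihydroxy-7-methoxy-6,8''-biflavone | COc1cc2oc(-c3ccc(OCc4ccccc4)cc3)cc(=O)c2c(O)c1-c1c(O)cc(O)c2c(=O)cc(-c3ccc(OCc4ccccc4)cc3)oc12
F7 | step 12 | 4',4'''-bis(benzyloxy)-5,5''-dihydroxy-7,7''-dimethoxy-6,8''-biflavone | COc1cc2oc(-c3ccc(OCc4ccccc4)cc3)cc(=O)c2c(O)c1-c1c(OC)cc(O)c2c(=O)cc(-c3ccc(OCc4ccccc4)cc3)oc12
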